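**Retrosynthetic overview**

- Target: trans-(3R,4R)-3,4-dibenzylbutyrolactone (ring E). The C3 benzyl ring (ring B) carries at O4 an erythro (7R,8S) guaiacylglycerol unit (ring A). The C4 benzyl carbon sits on C5 of a trans-(2S,3R)-2-aryl-3-hydroxymethyl-7-methoxy-2,3-dihydrobenzofuran (benzo ring C, dihydrofuran ring D, aryl ring F).
- Feature: ring D, O1–C2(ring F)–C3(CH2OH)–C3a–C7a, fused to guaiacyl ring C whose C5 (para to C7a) holds the chain, is the 8–5 union of a feruloyl unit with a 4-alkylguaiacol. It is cut at C3–C3a and O1–C2 to eugenol and an N-feruloyl oxazolidinone (peroxidase cross-coupling; the auxiliary is later cleaved to CH2OH).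
- Ring E is grown from the eugenol allyl group: hydroboration, oxidation to the acid, Evans alkylation with tert-butyl bromoacetate (sets lactone C4), reduction and lactonisation.
- The lactone C3–CH2(ring B) bond is made last by trans-selective enolate alkylation with a benzylic bromide. The bromide's C7–C8 bond comes from an Evans syn-aldol (aryloxyacetyl imide of methyl vanillate plus O-benzylvanillin), followed by Mitsunobu inversion at C7.
- Ring order: rings A, B, C and F are bought aromatic rings; ring D is closed first (step 4), ring E second (step 12); desilylation and hydrogenolysis finish.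

Key step: step 4

Assumption: the 4-benzyl auxiliary is taken to favour one trans diastereomer in step 4; the enantiomer used in step 2 is chosen to deliver the (2S,3S)-acyl product.

Shorthand in names: TBS = tert-butyldimethylsilyl; TBDPS = tert-butyldiphenylsilyl; DHB = (2S,3R)-2-(4-benzyloxy-3-methoxyphenyl)-3-[(tert-butyldiphenylsilyl)oxymethyl]-7-methoxy-2,3-dihydro-1-benzofuran-5-yl; C7/C8/C9 are the arylglycerol carbons (C7 benzylic).

**Route**

Step 1
Reactants: 1 ferulic acid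
Product: 3 (E)-3-[4-(TBS-oxy)-3-methoxyphenyl]acrylic acid, via bis-silyl derivative 2 (not isolated)
Conditions: TBSCl (2.3 equiv), imidazole, DMF, rt; then AcOH/THF/H2O, rt
Reagents that add atoms: tert-butyldimethylsilyl chloride, CC(C)(C)[Si](C)(C)Cl
Why: Silylation of phenol and acid followed by selective hydrolysis of the far more labile silyl ester masks the phenol so that it is not acylated in step 2.

Step 2
Reactants: 3 (E)-3-[4-(TBS-oxy)-3-methoxyphenyl]acrylic acid; 4a 4-benzyloxazolidin-2-one (the enantiomer that delivers 2S,3S in step 4)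
Product: 6 4-benzyl-3-[(E)-3-(4-TBS-oxy-3-methoxyphenyl)acryloyl]oxazolidin-2-one, via mixed pivalic anhydride 5 (not isolated)
Conditions: PivCl, Et3N, THF, −20 °C; then LiCl, 4a, −20 °C to rt
Reagents that add atoms: none
Why: N-Acylation of the oxazolidinone through the mixed pivalic anhydride (LiCl/Et3N protocol) is dependable for cinnamic acids and needs no strong base, the nucleophile attacking the less hindered cinnamoyl carbonyl.

Step 3
Reactants: 6 4-benzyl-3-[(E)-3-(4-TBS-oxy-3-methoxyphenyl)acryloyl]oxazolidin-2-one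
Product: 7 4-benzyl-3-[(E)-feruloyl]oxazolidin-2-one
Conditions: Bu4NF, AcOH, THF, 0 °C
Reagents that add atoms: none
Why: Buffered fluoride desilylation cleaves the aryl silyl ether without touching the enoyl imide and frees the phenol needed for radical formation.

Step 4
Reactants: 7 4-benzyl-3-[(E)-feruloyl]oxazolidin-2-one; 8 eugenol
Product: 10 4-benzyl-3-{[(2S,3S)-5-allyl-2-(4-hydroxy-3-methoxyphenyl)-7-methoxy-2,3-dihydro-1-benzofuran-3-yl]carbonyl}oxazolidin-2-one, via quinone methide 9 (not isolated)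
Conditions: horseradish peroxidase (cat.), 30% aq. H2O2 (syringe pump, until 7 is consumed), 8 (5 equiv), acetone/citrate–phosphate buffer pH 3.5 (1:2), rt
Reagents that add atoms: none
Why: The ferric heme, raised by H2O2 to its oxoferryl states, takes one electron and one proton from each phenol; the feruloyl radical (spin at C8, alpha to the imide carbonyl) and the eugenol radical (spin at C5, ortho to the phenol oxygen) combine to form the C3–C3a bond, and tautomerisation of the cyclohexadienone gives quinone methide 9. The closest known reactions are the peroxidase- or Ag2O-mediated 8–5 dehydrodimerisation of ferulates, including ferulic amides of chiral auxiliaries, and the beta-5 cross-coupling of monolignols with 4-alkylguaiacols. Ring D then closes by 5-exo-trig addition of the eugenol oxygen to the exocyclic methide carbon (O1–C2 bond). C3 is set in the radical coupling, where the benzyl group of the auxiliary on the s-cis acyl imide screens one face of C8, and C2 is set in the ring closure, the aryl group ending anti to the C3 acyl group (trans). The step needs cross- over homo-coupling and C5- over O-coupling of eugenol: excess eugenol, a slow peroxide feed and the acidic buffer serve the first, and the allyl group blocking the para position leaves C5 as the only carbon site. Because the auxiliary is still attached, the two trans products are diastereomers, so 10 should be obtainable as one stereoisomer by chromatography or crystallisation.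

Step 5
Reactants: 10 4-benzyl-3-{[(2S,3S)-5-allyl-2-(4-hydroxy-3-methoxyphenyl)-7-methoxy-2,3-dihydro-1-benzofuran-3-yl]carbonyl}oxazolidin-2-one
Product: 11 4-[(2S,3R)-5-allyl-3-(hydroxymethyl)-7-methoxy-2,3-dihydro-1-benzofuran-2-yl]-2-methoxyphenol
Conditions: LiBH4 (3 equiv), MeOH, THF, 0 °C to rt
Reagents that add atoms: none
Why: Reductive cleavage of the N-acyl oxazolidinone by LiBH4 gives the primary alcohol and returns the auxiliary, and the weakly basic hydride should neither epimerise C3 nor open ring D by beta-elimination.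

Step 6
Reactants: 11 4-[(2S,3R)-5-allyl-3-(hydroxymethyl)-7-methoxy-2,3-dihydro-1-benzofuran-2-yl]-2-methoxyphenol
Product: 12 [(2S,3R)-5-allyl-2-(4-benzyloxy-3-methoxyphenyl)-7-methoxy-2,3-dihydro-1-benzofuran-3-yl]methanol
Conditions: BnBr, K2CO3, acetone, 50 °C
Reagents that add atoms: benzyl bromide, BrCc1ccccc1
Why: Williamson ether synthesis in which only the phenol is deprotonated by carbonate, so benzylation is selective for the phenolic oxygen.

Step 7
Reactants: 12 [(2S,3R)-5-allyl-2-(4-benzyloxy-3-methoxyphenyl)-7-methoxy-2,3-dihydro-1-benzofuran-3-yl]methanol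
Product: 13 (2S,3R)-5-allyl-2-(4-benzyloxy-3-methoxyphenyl)-3-[(TBDPS-oxy)methyl]-7-methoxy-2,3-dihydro-1-benzofuran
Conditions: TBDPSCl, imidazole, DMF, rt
Reagents that add atoms: tert-butyldiphenylsilyl chloride, CC(C)(C)[Si](Cl)(c1ccccc1)c1ccccc1
Why: Silylation of the primary alcohol, the TBDPS ether being chosen because it survives the acid of step 12 and is removed by fluoride at the end.

Step 8
Reactants: 13 (2S,3R)-5-allyl-2-(4-benzyloxy-3-methoxyphenyl)-3-[(TBDPS-oxy)methyl]-7-methoxy-2,3-dihydro-1-benzofuran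
Product: 15 3-DHB-propan-1-ol, via B-alkyl-9-BBN borane 14 (not isolated)
Conditions: 9-BBN, THF, 0 °C to rt; then 3 M NaOH, 30% H2O2, 0 °C
Reagents that add atoms: hydrogen peroxide, OO
Why: Brown hydroboration–oxidation places boron on the terminal allyl carbon (anti-Markovnikov) and alkaline peroxide replaces it by hydroxyl with the ethers untouched.

Step 9
Reactants: 15 3-DHB-propan-1-ol
Product: 16 3-DHB-propanoic acid
Conditions: TEMPO (0.2 equiv), PhI(OAc)2 (2.2 equiv), MeCN/H2O (1:1), rt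
Reagents that add atoms: water, O
Why: TEMPO/PhI(OAc)2 oxidation in aqueous acetonitrile takes the primary alcohol through the aldehyde hydrate to the carboxylic acid and leaves aryl ethers, the benzyl ether and the silyl ether alone.

Step 10
Reactants: 16 3-DHB-propanoic acid; 4 (S)-4-benzyloxazolidin-2-one
Product: 18 (S)-4-benzyl-3-(3-DHB-propanoyl)oxazolidin-2-one, via mixed pivalic anhydride 17 (not isolated)
Conditions: PivCl, Et3N, THF, −20 °C; then LiCl, 4, −20 °C to rt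
Reagents that add atoms: none
Why: N-Acylation through the mixed pivalic anhydride as in step 2 installs the auxiliary for the Evans alkylation.

Step 11
Reactants: 18 (S)-4-benzyl-3-(3-DHB-propanoyl)oxazolidin-2-one; 19 tert-butyl bromoacetate
Product: 21 tert-butyl (3R)-3-(DHB-methyl)-4-[(S)-4-benzyl-2-oxooxazolidin-3-yl]-4-oxobutanoate, via sodium Z-enolate 20 (not isolated)
Conditions: NaN(SiMe3)2, THF, −78 °C; then 19, −78 to −50 °C
Reagents that add atoms: none
Why: Evans asymmetric alkylation in which the chelated sodium Z-enolate is attacked on the face away from the benzyl group of the (S)-auxiliary, setting the later lactone C4 as R.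

Step 12
Reactants: 21 tert-butyl (3R)-3-(DHB-methyl)-4-[(S)-4-benzyl-2-oxooxazolidin-3-yl]-4-oxobutanoate
Product: 23 (4R)-4-(DHB-methyl)dihydrofuran-2(3H)-one, via hydroxy tert-butyl ester 22 (not isolated)
Conditions: LiBH4, MeOH, THF, 0 °C; extractive work-up; then TFA, CH2Cl2, 0 °C
Reagents that add atoms: none
Why: LiBH4 reduction of the imide carbonyl gives the primary alcohol with the tert-butyl ester intact, and acid-catalysed lactonisation with loss of the tert-butyl group closes ring E without involving the stereocentre.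

Step 13
Reactants: 24 (R)-4-benzyloxazolidin-2-one; 25 bromoacetyl bromide
Product: 27 (R)-4-benzyl-3-(bromoacetyl)oxazolidin-2-one, via lithium oxazolidinide 26 (not isolated)
Conditions: n-BuLi, THF, −78 °C; then 25, −78 °C
Reagents that add atoms: none
Why: N-Acylation of the lithiated oxazolidinone, which attacks the acyl bromide much faster than the alkyl bromide.

Step 14
Reactants: 27 (R)-4-benzyl-3-(bromoacetyl)oxazolidin-2-one; 28 methyl vanillate
Product: 29 methyl 4-{2-[(R)-4-benzyl-2-oxooxazolidin-3-yl]-2-oxoethoxy}-3-methoxybenzoate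
Conditions: K2CO3, acetone, rt
Reagents that add atoms: none
Why: Williamson ether synthesis in which the vanillate phenoxide displaces the activated alpha-bromide of the imide (SN2) under mild carbonate conditions.

Step 15
Reactants: 29 methyl 4-{2-[(R)-4-benzyl-2-oxooxazolidin-3-yl]-2-oxoethoxy}-3-methoxybenzoate; 30 4-benzyloxy-3-methoxybenzaldehyde
Product: 33 methyl 4-{[(1S,2R)-3-[(R)-4-benzyl-2-oxooxazolidin-3-yl]-1-(4-benzyloxy-3-methoxyphenyl)-1-hydroxy-3-oxopropan-2-yl]oxy}-3-methoxybenzoate, via boron Z-enolate 31 (not isolated), via boron aldolate 32 (not isolated)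
Conditions: Bu2BOTf, i-Pr2NEt, CH2Cl2, −78 to 0 °C; then 30, −78 to 0 °C; then pH 7 phosphate buffer, MeOH, 30% H2O2, 0 °C
Reagents that add atoms: none
Why: Evans syn-aldol reaction in which the boron Z-enolate adds through a Zimmerman–Traxler chair on the face away from the benzyl group of the (R)-auxiliary, giving the syn adduct that becomes the (7S,8S) threo diol in step 16.

Step 16
Reactants: 33 methyl 4-{[(1S,2R)-3-[(R)-4-benzyl-2-oxooxazolidin-3-yl]-1-(4-benzyloxy-3-methoxyphenyl)-1-hydroxy-3-oxopropan-2-yl]oxy}-3-methoxybenzoate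
Product: 34 methyl 4-{[(1S,2S)-1-(4-benzyloxy-3-methoxyphenyl)-1,3-dihydroxypropan-2-yl]oxy}-3-methoxybenzoate
Conditions: NaBH4, THF/H2O (4:1), 0 °C to rt
Reagents that add atoms: none
Why: Borohydride reductive cleavage of the N-acyl oxazolidinone gives the primary alcohol and the free auxiliary, and NaBH4 does not reduce the aryl methyl ester.

Step 17
Reactants: 34 methyl 4-{[(1S,2S)-1-(4-benzyloxy-3-methoxyphenyl)-1,3-dihydroxypropan-2-yl]oxy}-3-methoxybenzoate
Product: 35 methyl 4-{[(1S,2S)-1-(4-benzyloxy-3-methoxyphenyl)-1-hydroxy-3-(TBS-oxy)propan-2-yl]oxy}-3-methoxybenzoate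
Conditions: TBSCl (1.05 equiv), imidazole, CH2Cl2, 0 °C
Reagents that add atoms: tert-butyldimethylsilyl chloride, CC(C)(C)[Si](C)(C)Cl
Why: Selective silylation of the primary hydroxyl over the hindered secondary benzylic hydroxyl.

Step 18
Reactants: 35 methyl 4-{[(1S,2S)-1-(4-benzyloxy-3-methoxyphenyl)-1-hydroxy-3-(TBS-oxy)propan-2-yl]oxy}-3-methoxybenzoate
Product: 36 (1R,2S)-1-(4-benzyloxy-3-methoxyphenyl)-2-[2-methoxy-4-(methoxycarbonyl)phenoxy]-3-(TBS-oxy)propyl 4-nitrobenzoate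
Conditions: 4-O2NC6H4CO2H, PPh3, DIAD, toluene, −20 °C to rt
Reagents that add atoms: 4-nitrobenzoic acid, O=C(O)c1ccc(cc1)[N+](=O)[O-]
Why: Mitsunobu reaction in which the benzylic alcohol is activated as its oxyphosphonium ion and displaced by 4-nitrobenzoate with inversion (SN2), turning C7 from S to R and the threo into the erythro series.

Step 19
Reactants: 36 (1R,2S)-1-(4-benzyloxy-3-methoxyphenyl)-2-[2-methoxy-4-(methoxycarbonyl)phenoxy]-3-(TBS-oxy)propyl 4-nitrobenzoate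
Product: 37 methyl 4-{[(1R,2S)-1-(4-benzyloxy-3-methoxyphenyl)-1-hydroxy-3-(TBS-oxy)propan-2-yl]oxy}-3-methoxybenzoate
Conditions: K2CO3 (cat.), MeOH, 0 °C
Reagents that add atoms: none
Why: Methanolysis (transesterification) of the activated 4-nitrobenzoate frees the inverted C7 hydroxyl, while the aryl methyl ester is unchanged by methoxide exchange and the primary silyl ether is stable.

Step 20
Reactants: 37 methyl 4-{[(1R,2S)-1-(4-benzyloxy-3-methoxyphenyl)-1-hydroxy-3-(TBS-oxy)propan-2-yl]oxy}-3-methoxybenzoate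
Product: 38 methyl 4-{[(1R,2S)-1-(4-benzyloxy-3-methoxyphenyl)-1,3-bis(TBS-oxy)propan-2-yl]oxy}-3-methoxybenzoate
Conditions: TBSOTf, 2,6-lutidine, CH2Cl2, −78 to 0 °C
Reagents that add atoms: tert-butyldimethylsilyl triflate, CC(C)(C)[Si](C)(C)OS(=O)(=O)C(F)(F)F
Why: Silylation of the hindered secondary benzylic alcohol with the silyl triflate and a non-nucleophilic base.

Step 21
Reactants: 38 methyl 4-{[(1R,2S)-1-(4-benzyloxy-3-methoxyphenyl)-1,3-bis(TBS-oxy)propan-2-yl]oxy}-3-methoxybenzoate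
Product: 39 (4-{[(1R,2S)-1-(4-benzyloxy-3-methoxyphenyl)-1,3-bis(TBS-oxy)propan-2-yl]oxy}-3-methoxyphenyl)methanol
Conditions: i-Bu2AlH (3 equiv), CH2Cl2, −78 to 0 °C; aq. potassium sodium tartrate
Reagents that add atoms: none
Why: Hydride reduction of the aryl ester to the benzylic alcohol by i-Bu2AlH, to which silyl and benzyl ethers are inert.

Step 22
Reactants: 39 (4-{[(1R,2S)-1-(4-benzyloxy-3-methoxyphenyl)-1,3-bis(TBS-oxy)propan-2-yl]oxy}-3-methoxyphenyl)methanol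
Product: 40 1-benzyloxy-4-{(1R,2S)-2-[4-(bromomethyl)-2-methoxyphenoxy]-1,3-bis(TBS-oxy)propyl}-2-methoxybenzene
Conditions: CBr4, PPh3, CH2Cl2, 0 °C; used at once
Reagents that add atoms: carbon tetrabromide, BrC(Br)(Br)Br
Why: Appel bromination converts the primary benzylic alcohol into the bromide under neutral conditions that spare the silyl ethers.

Step 23
Reactants: 23 (4R)-4-(DHB-methyl)dihydrofuran-2(3H)-one; 40 1-benzyloxy-4-{(1R,2S)-2-[4-(bromomethyl)-2-methoxyphenoxy]-1,3-bis(TBS-oxy)propyl}-2-methoxybenzene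
Product: 42 (3R,4R)-3-(4-{[(1R,2S)-1-(4-benzyloxy-3-methoxyphenyl)-1,3-bis(TBS-oxy)propan-2-yl]oxy}-3-methoxybenzyl)-4-(DHB-methyl)dihydrofuran-2(3H)-one, via lithium enolate 41 (not isolated)
Conditions: LiN(i-Pr)2 (LDA), THF, −78 °C; then 40, DMPU, −78 to −40 °C
Reagents that add atoms: none
Why: Alkylation of the lithium enolate of a beta-substituted gamma-butyrolactone, the bromide approaching the face anti to the C4 substituent, which sets C3 as R and gives the trans lactone.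

Step 24
Reactants: 42 (3R,4R)-3-(4-{[(1R,2S)-1-(4-benzyloxy-3-methoxyphenyl)-1,3-bis(TBS-oxy)propan-2-yl]oxy}-3-methoxybenzyl)-4-(DHB-methyl)dihydrofuran-2(3H)-one
Product: 43 (3R,4R)-3-(4-{[(1R,2S)-1-(4-benzyloxy-3-methoxyphenyl)-1,3-dihydroxypropan-2-yl]oxy}-3-methoxybenzyl)-4-{[(2S,3R)-2-(4-benzyloxy-3-methoxyphenyl)-3-(hydroxymethyl)-7-methoxy-2,3-dihydro-1-benzofuran-5-yl]methyl}dihydrofuran-2(3H)-one
Conditions: Bu4NF, AcOH, THF, rt
Reagents that add atoms: none
Why: Fluoride desilylation removes the TBDPS and both TBS ethers, with acetic acid buffering the medium so that the lactone and the benzylic alcohol are not harmed.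

Step 25
Reactants: 43 (3R,4R)-3-(4-{[(1R,2S)-1-(4-benzyloxy-3-methoxyphenyl)-1,3-dihydroxypropan-2-yl]oxy}-3-methoxybenzyl)-4-{[(2S,3R)-2-(4-benzyloxy-3-methoxyphenyl)-3-(hydroxymethyl)-7-methoxy-2,3-dihydro-1-benzofuran-5-yl]methyl}dihydrofuran-2(3H)-one
Product: 44 CNP0298853.1
Conditions: H2 (1 atm), Pd/C (palladium on carbon), EtOAc/EtOH, rt, short contact time
Reagents that add atoms: none
Why: Hydrogenolysis of the two phenolic benzyl ethers under neutral conditions should be faster than cleavage of the benzylic C7–OH or O1–C2 bonds and gives the target.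

**Compound list**

1 | ferulic acid | COc1cc(/C=C/C(=O)O)ccc1O | starting material
2 | TBS (E)-3-[4-(TBS-oxy)-3-methoxyphenyl]acrylate (formed in situ) | COc1cc(/C=C/C(=O)O[Si](C)(C)C(C)(C)C)ccc1O[Si](C)(C)C(C)(C)C | intermediate
3 | (E)-3-[4-(TBS-oxy)-3-methoxyphenyl]acrylic acid | COc1cc(/C=C/C(=O)O)ccc1O[Si](C)(C)C(C)(C)C | intermediate
4 | (S)-4-benzyloxazolidin-2-one | O=C1N[C@@H](Cc2ccccc2)CO1 | starting material
4a | 4-benzyloxazolidin-2-one (one enantiomer; drawn without its configuration here and in 6, 7, 9 and 10) | O=C1NC(Cc2ccccc2)CO1 | starting material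
5 | mixed pivalic anhydride of 3 (formed in situ) | COc1cc(/C=C/C(=O)OC(=O)C(C)(C)C)ccc1O[Si](C)(C)C(C)(C)C | intermediate
6 | 4-benzyl-3-[(E)-3-(4-TBS-oxy-3-methoxyphenyl)acryloyl]oxazolidin-2-one | COc1cc(/C=C/C(=O)N2C(Cc3ccccc3)COC2=O)ccc1O[Si](C)(C)C(C)(C)C | intermediate
7 | 4-benzyl-3-[(E)-feruloyl]oxazolidin-2-one | COc1cc(/C=C/C(=O)N2C(Cc3ccccc3)COC2=O)ccc1O | intermediate
8 | eugenol (4-allyl-2-methoxyphenol) | C=CCc1ccc(O)c(OC)c1 | starting material
9 | 4-benzyl-3-[(2R)-2-(5-allyl-2-hydroxy-3-methoxyphenyl)-3-(3-methoxy-4-oxocyclohexa-2,5-dien-1-ylidene)propanoyl]oxazolidin-2-one (quinone methide, formed in situ) | C=CCc1cc(OC)c(O)c(c1)[C@H](C(=O)N1C(Cc2ccccc2)COC1=O)C=C1C=CC(=O)C(OC)=C1 | intermediate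
10 | 4-benzyl-3-{[(2S,3S)-5-allyl-2-(4-hydroxy-3-methoxyphenyl)-7-methoxy-2,3-dihydro-1-benzofuran-3-yl]carbonyl}oxazolidin-2-one (trans) | C=CCc1cc(OC)c2c(c1)[C@H](C(=O)N1C(Cc3ccccc3)COC1=O)[C@@H](c1ccc(O)c(OC)c1)O2 | intermediate
11 | 4-[(2S,3R)-5-allyl-3-(hydroxymethyl)-7-methoxy-2,3-dihydro-1-benzofuran-2-yl]-2-methoxyphenol | C=CCc1cc(OC)c2c(c1)[C@H](CO)[C@@H](c1ccc(O)c(OC)c1)O2 | intermediate
12 | [(2S,3R)-5-allyl-2-(4-benzyloxy-3-methoxyphenyl)-7-methoxy-2,3-dihydro-1-benzofuran-3-yl]methanol | C=CCc1cc(OC)c2c(c1)[C@H](CO)[C@@H](c1ccc(OCc3ccccc3)c(OC)c1)O2 | intermediate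
13 | (2S,3R)-5-allyl-2-(4-benzyloxy-3-methoxyphenyl)-3-[(TBDPS-oxy)methyl]-7-methoxy-2,3-dihydro-1-benzofuran | C=CCc1cc(OC)c2c(c1)[C@H](CO[Si](c3ccccc3)(c3ccccc3)C(C)(C)C)[C@@H](c1ccc(OCc3ccccc3)c(OC)c1)O2 | intermediate
14 | 9-(3-DHB-propyl)-9-borabicyclo[3.3.1]nonane (formed in situ) | B1(CCCc2cc(OC)c3c(c2)[C@H](CO[Si](c4ccccc4)(c4ccccc4)C(C)(C)C)[C@@H](c2ccc(OCc4ccccc4)c(OC)c2)O3)C2CCCC1CCC2 | intermediate
15 | 3-DHB-propan-1-ol | OCCCc1cc(OC)c2c(c1)[C@H](CO[Si](c3ccccc3)(c3ccccc3)C(C)(C)C)[C@@H](c1ccc(OCc3ccccc3)c(OC)c1)O2 | intermediate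
16 | 3-DHB-propanoic acid | OC(=O)CCc1cc(OC)c2c(c1)[C@H](CO[Si](c3ccccc3)(c3ccccc3)C(C)(C)C)[C@@H](c1ccc(OCc3ccccc3)c(OC)c1)O2 | intermediate
17 | mixed pivalic anhydride of 16 (formed in situ) | CC(C)(C)C(=O)OC(=O)CCc1cc(OC)c2c(c1)[C@H](CO[Si](c3ccccc3)(c3ccccc3)C(C)(C)C)[C@@H](c1ccc(OCc3ccccc3)c(OC)c1)O2 | intermediate
18 | (S)-4-benzyl-3-(3-DHB-propanoyl)oxazolidin-2-one | O=C(CCc1cc(OC)c2c(c1)[C@H](CO[Si](c3ccccc3)(c3ccccc3)C(C)(C)C)[C@@H](c1ccc(OCc3ccccc3)c(OC)c1)O2)N1[C@@H](Cc2ccccc2)COC1=O | intermediate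
19 | tert-butyl bromoacetate | CC(C)(C)OC(=O)CBr | starting material
20 | sodium (Z)-enolate of 18 (formed in situ) | [Na+].[O-]/C(=C\Cc1cc(OC)c2c(c1)[C@H](CO[Si](c3ccccc3)(c3ccccc3)C(C)(C)C)[C@@H](c1ccc(OCc3ccccc3)c(OC)c1)O2)N1[C@@H](Cc2ccccc2)COC1=O | intermediate
21 | tert-butyl (3R)-3-(DHB-methyl)-4-[(S)-4-benzyl-2-oxooxazolidin-3-yl]-4-oxobutanoate | CC(C)(C)OC(=O)C[C@@H](Cc1cc(OC)c2c(c1)[C@H](CO[Si](c3ccccc3)(c3ccccc3)C(C)(C)C)[C@@H](c1ccc(OCc3ccccc3)c(OC)c1)O2)C(=O)N1[C@@H](Cc2ccccc2)COC1=O | intermediate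
22 | tert-butyl (3R)-3-(DHB-methyl)-4-hydroxybutanoate (crude, taken on) | CC(C)(C)OC(=O)C[C@@H](Cc1cc(OC)c2c(c1)[C@H](CO[Si](c3ccccc3)(c3ccccc3)C(C)(C)C)[C@@H](c1ccc(OCc3ccccc3)c(OC)c1)O2)CO | intermediate
23 | (4R)-4-(DHB-methyl)dihydrofuran-2(3H)-one | O=C1C[C@@H](Cc2cc(OC)c3c(c2)[C@H](CO[Si](c4ccccc4)(c4ccccc4)C(C)(C)C)[C@@H](c2ccc(OCc4ccccc4)c(OC)c2)O3)CO1 | intermediate
24 | (R)-4-benzyloxazolidin-2-one | O=C1N[C@H](Cc2ccccc2)CO1 | starting material
25 | bromoacetyl bromide | BrCC(Br)=O | starting material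
26 | lithium salt of 24 (formed in situ) | [Li+].O=C1[N-][C@H](Cc2ccccc2)CO1 | intermediate
27 | (R)-4-benzyl-3-(bromoacetyl)oxazolidin-2-one | BrCC(=O)N1[C@H](Cc2ccccc2)COC1=O | intermediate
28 | methyl vanillate (methyl 4-hydroxy-3-methoxybenzoate) | COC(=O)c1ccc(O)c(OC)c1 | starting material
29 | methyl 4-{2-[(R)-4-benzyl-2-oxooxazolidin-3-yl]-2-oxoethoxy}-3-methoxybenzoate | COC(=O)c1ccc(OCC(=O)N2[C@H](Cc3ccccc3)COC2=O)c(OC)c1 | intermediate
30 | 4-benzyloxy-3-methoxybenzaldehyde | COc1cc(C=O)ccc1OCc1ccccc1 | starting material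
31 | dibutylboron (Z)-enolate of 29 (formed in situ) | CCCCB(CCCC)O/C(=C\Oc1ccc(C(=O)OC)cc1OC)N1[C@H](Cc2ccccc2)COC1=O | intermediate
32 | O-dibutylboryl aldolate of 33 (formed in situ) | COc1cc([C@H](OB(CCCC)CCCC)[C@H](C(=O)N2[C@H](Cc3ccccc3)COC2=O)Oc2ccc(C(=O)OC)cc2OC)ccc1OCc1ccccc1 | intermediate
33 | methyl 4-{[(1S,2R)-3-[(R)-4-benzyl-2-oxooxazolidin-3-yl]-1-(4-benzyloxy-3-methoxyphenyl)-1-hydroxy-3-oxopropan-2-yl]oxy}-3-methoxybenzoate (syn aldol) | COc1cc([C@H](O)[C@H](C(=O)N2[C@H](Cc3ccccc3)COC2=O)Oc2ccc(C(=O)OC)cc2OC)ccc1OCc1ccccc1 | intermediate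
34 | methyl 4-{[(1S,2S)-1-(4-benzyloxy-3-methoxyphenyl)-1,3-dihydroxypropan-2-yl]oxy}-3-methoxybenzoate (threo) | COc1cc([C@H](O)[C@H](CO)Oc2ccc(C(=O)OC)cc2OC)ccc1OCc1ccccc1 | intermediate
35 | methyl 4-{[(1S,2S)-1-(4-benzyloxy-3-methoxyphenyl)-1-hydroxy-3-(TBS-oxy)propan-2-yl]oxy}-3-methoxybenzoate | COc1cc([C@H](O)[C@H](CO[Si](C)(C)C(C)(C)C)Oc2ccc(C(=O)OC)cc2OC)ccc1OCc1ccccc1 | intermediate
36 | (1R,2S)-1-(4-benzyloxy-3-methoxyphenyl)-2-[2-methoxy-4-(methoxycarbonyl)phenoxy]-3-(TBS-oxy)propyl 4-nitrobenzoate (erythro) | COc1cc([C@@H](OC(=O)c2ccc(cc2)[N+](=O)[O-])[C@H](CO[Si](C)(C)C(C)(C)C)Oc2ccc(C(=O)OC)cc2OC)ccc1OCc1ccccc1 | intermediate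
37 | methyl 4-{[(1R,2S)-1-(4-benzyloxy-3-methoxyphenyl)-1-hydroxy-3-(TBS-oxy)propan-2-yl]oxy}-3-methoxybenzoate (erythro) | COc1cc([C@@H](O)[C@H](CO[Si](C)(C)C(C)(C)C)Oc2ccc(C(=O)OC)cc2OC)ccc1OCc1ccccc1 | intermediate
38 | methyl 4-{[(1R,2S)-1-(4-benzyloxy-3-methoxyphenyl)-1,3-bis(TBS-oxy)propan-2-yl]oxy}-3-methoxybenzoate | COc1cc([C@@H](O[Si](C)(C)C(C)(C)C)[C@H](CO[Si](C)(C)C(C)(C)C)Oc2ccc(C(=O)OC)cc2OC)ccc1OCc1ccccc1 | intermediate
39 | (4-{[(1R,2S)-1-(4-benzyloxy-3-methoxyphenyl)-1,3-bis(TBS-oxy)propan-2-yl]oxy}-3-methoxyphenyl)methanol | COc1cc([C@@H](O[Si](C)(C)C(C)(C)C)[C@H](CO[Si](C)(C)C(C)(C)C)Oc2ccc(CO)cc2OC)ccc1OCc1ccccc1 | intermediate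
40 | 1-benzyloxy-4-{(1R,2S)-2-[4-(bromomethyl)-2-methoxyphenoxy]-1,3-bis(TBS-oxy)propyl}-2-methoxybenzene | COc1cc([C@@H](O[Si](C)(C)C(C)(C)C)[C@H](CO[Si](C)(C)C(C)(C)C)Oc2ccc(CBr)cc2OC)ccc1OCc1ccccc1 | intermediate
41 | lithium enolate of 23 (formed in situ) | [Li+].[O-]C1=C[C@@H](Cc2cc(OC)c3c(c2)[C@H](CO[Si](c4ccccc4)(c4ccccc4)C(C)(C)C)[C@@H](c2ccc(OCc4ccccc4)c(OC)c2)O3)CO1 | intermediate
42 | (3R,4R)-3-(4-{[(1R,2S)-1-(4-benzyloxy-3-methoxyphenyl)-1,3-bis(TBS-oxy)propan-2-yl]oxy}-3-methoxybenzyl)-4-(DHB-methyl)dihydrofuran-2(3H)-one | COc1cc([C@@H](O[Si](C)(C)C(C)(C)C)[C@H](CO[Si](C)(C)C(C)(C)C)Oc2ccc(C[C@H]3C(=O)OC[C@@H]3Cc3cc(OC)c4c(c3)[C@H](CO[Si](c5ccccc5)(c5ccccc5)C(C)(C)C)[C@@H](c3ccc(OCc5ccccc5)c(OC)c3)O4)cc2OC)ccc1OCc1ccccc1 | intermediate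
43 | (3R,4R)-3-(4-{[(1R,2S)-1-(4-benzyloxy-3-methoxyphenyl)-1,3-dihydroxypropan-2-yl]oxy}-3-methoxybenzyl)-4-{[(2S,3R)-2-(4-benzyloxy-3-methoxyphenyl)-3-(hydroxymethyl)-7-methoxy-2,3-dihydro-1-benzofuran-5-yl]methyl}dihydrofuran-2(3H)-one | COc1cc([C@@H](O)[C@H](CO)Oc2ccc(C[C@H]3C(=O)OC[C@@H]3Cc3cc(OC)c4c(c3)[C@H](CO)[C@@H](c3ccc(OCc5ccccc5)c(OC)c3)O4)cc2OC)ccc1OCc1ccccc1 | intermediate
44 | CNP0298853.1, (3R,4R)-3-(4-{[(1R,2S)-1,3-dihydroxy-1-(4-hydroxy-3-methoxyphenyl)propan-2-yl]oxy}-3-methoxybenzyl)-4-{[(2S,3R)-2-(4-hydroxy-3-methoxyphenyl)-3-(hydroxymethyl)-7-methoxy-2,3-dihydro-1-benzofuran-5-yl]methyl}dihydrofuran-2(3H)-one | COc1cc([C@@H](O)[C@H](CO)Oc2ccc(C[C@H]3C(=O)OC[C@@H]3Cc3cc(OC)c4c(c3)[C@H](CO)[C@@H](c3ccc(O)c(OC)c3)O4)cc2OC)ccc1O | target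

**Step count and risks**

Total step count: 25. Longest linear sequence: 15 steps (steps 1–12, then 23–25); the bromide branch (steps 13–22) is 10 steps.

Risk 1, step 4. Each phenol may dimerise with itself faster than the two cross-couple, the eugenol radical may couple through oxygen instead of C5, and the non-chelated auxiliary may give only a weak facial bias. The fallback uses known rhodium-carbenoid C–H insertion chemistry, sets out from eugenol 8 and rejoins the route at 12.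
- Eugenol 8 is iodinated ortho to the hydroxyl (I2, aq. NaHCO3, THF, 0 °C) to 4-allyl-2-iodo-6-methoxyphenol F1.
- Mitsunobu etherification with commercial 4-benzyloxy-3-methoxybenzyl alcohol (PPh3, DIAD, THF) gives 5-allyl-2-[(4-benzyloxy-3-methoxyphenyl)methoxy]-1-iodo-3-methoxybenzene F2.
- Palladium-catalysed coupling with ethyl diazoacetate (Pd(PPh3)4, Ag2CO3, Et3N, toluene, rt) gives ethyl 2-{5-allyl-2-[(4-benzyloxy-3-methoxyphenyl)methoxy]-3-methoxyphenyl}-2-diazoacetate F3.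
- The carbenoid formed with dirhodium tetrakis[N-phthaloyl-(R)-tert-leucinate], Rh2(R-PTTL)4 (or its mirror image, whichever sets C2 as S), inserts into the benzylic ether C–H bond and closes ring D as ethyl (2S,3R)-5-allyl-2-(4-benzyloxy-3-methoxyphenyl)-7-methoxy-2,3-dihydro-1-benzofuran-3-carboxylate F4 (cis).
- NaOEt in EtOH epimerises C3 to the trans ester, ethyl (2S,3S)-5-allyl-2-(4-benzyloxy-3-methoxyphenyl)-7-methoxy-2,3-dihydro-1-benzofuran-3-carboxylate F5, and LiAlH4 (THF, 0 °C) reduces it to 12.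

Risk 2, step 18. The electron-rich benzylic oxyphosphonium ion may ionise before it is displaced, which erodes the inversion at C7, or it may eliminate. The fallback sets out from 35 and rejoins at 37, replacing steps 18 and 19.
- Dess–Martin periodinane (NaHCO3, CH2Cl2, rt) oxidises 35 without touching C8 to methyl 4-{[(2S)-1-(4-benzyloxy-3-methoxyphenyl)-1-oxo-3-(TBS-oxy)propan-2-yl]oxy}-3-methoxybenzoate F6.
- Chelation-controlled reduction with Zn(BH4)2 (Et2O, −30 °C) follows; hydride enters the zinc chelate of the carbonyl and aryloxy oxygens from the side of the C8 hydrogen and should give the anti (erythro) alcohol 37.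

Risk 3, step 25. Once the para-phenol is free, the benzylic C7–OH bond, and to a lesser degree the benzylic O1–C2 ether of ring D, may be cleaved on palladium by continued hydrogenolysis. The fallback changes the order of unmasking so that the free para-hydroxybenzylic alcohol never meets the catalyst; it sets out from 42 and rejoins at 44.
- 42 is debenzylated first (H2, Pd/C, EtOAc, rt) while C7–O still carries its silyl group, giving (3R,4R)-3-(4-{[(1R,2S)-1-(4-hydroxy-3-methoxyphenyl)-1,3-bis(TBS-oxy)propan-2-yl]oxy}-3-methoxybenzyl)-4-{[(2S,3R)-2-(4-hydroxy-3-methoxyphenyl)-3-[(TBDPS-oxy)methyl]-7-methoxy-2,3-dihydro-1-benzofuran-5-yl]methyl}dihydrofuran-2(3H)-one F7.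
- The three silyl ethers of F7 are then removed with Bu4NF/AcOH (THF, rt) to give 44.

**Further compounds**

F1 | step 4 | 4-allyl-2-iodo-6-methoxyphenol | C=CCc1cc(I)c(O)c(OC)c1
F2 | step 4 | 5-allyl-2-[(4-benzyloxy-3-methoxyphenyl)methoxy]-1-iodo-3-methoxybenzene | C=CCc1cc(I)c(OCc2ccc(OCc3ccccc3)c(OC)c2)c(OC)c1
F3 | step 4 | ethyl 2-{5-allyl-2-[(4-benzyloxy-3-methoxyphenyl)methoxy]-3-methoxyphenyl}-2-diazoacetate | CCOC(=O)C(=[N+]=[N-])c1cc(CC=C)cc(OC)c1OCc1ccc(OCc2ccccc2)c(OC)c1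
F4 | step 4 | ethyl (2S,3R)-5-allyl-2-(4-benzyloxy-3-methoxyphenyl)-7-methoxy-2,3-dihydro-1-benzofuran-3-carboxylate (cis) | C=CCc1cc(OC)c2c(c1)[C@@H](C(=O)OCC)[C@@H](c1ccc(OCc3ccccc3)c(OC)c1)O2
F5 | step 4 | ethyl (2S,3S)-5-allyl-2-(4-benzyloxy-3-methoxyphenyl)-7-methoxy-2,3-dihydro-1-benzofuran-3-carboxylate (trans) | C=CCc1cc(OC)c2c(c1)[C@H](C(=O)OCC)[C@@H](c1ccc(OCc3ccccc3)c(OC)c1)O2
F6 | step 18 | methyl 4-{[(2S)-1-(4-benzyloxy-3-methoxyphenyl)-1-oxo-3-(TBS-oxy)propan-2-yl]oxy}-3-methoxybenzoate | COc1cc(C(=O)[C@H](CO[Si](C)(C)C(C)(C)C)Oc2ccc(C(=O)OC)cc2OC)ccc1OCc1ccccc1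
F7 | step 25 | (3R,4R)-3-(4-{[(1R,2S)-1-(4-hydroxy-3-methoxyphenyl)-1,3-bis(TBS-oxy)propan-2-yl]oxy}-3-methoxybenzyl)-4-{[(2S,3R)-2-(4-hydroxy-3-methoxyphenyl)-3-[(TBDPS-oxy)methyl]-7-methoxy-2,3-dihydro-1-benzofuran-5-yl]methyl}dihydrofuran-2(3H)-one | COc1cc([C@@H](O[Si](C)(C)C(C)(C)C)[C@H](CO[Si](C)(C)C(C)(C)C)Oc2ccc(C[C@H]3C(=O)OC[C@@H]3Cc3cc(OC)c4c(c3)[C@H](CO[Si](c5ccccc5)(c5ccccc5)C(C)(C)C)[C@@H](c3ccc(O)c(OC)c3)O4)cc2OC)ccc1O
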